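**Retrosynthetic overview**

1. The target is reached last by global O-debenzylation and loss (decarboxylation) of a temporary benzyl ester on C1 of a fully assembled, cis-fused furofuranone.
2. Key disconnection: tetrahydrofuran ring B (C1–C5–C6–O7–C8) ⇒ the cyclopropane C1–C5–C6 of a 3-oxabicyclo[3.1.0]hexan-2-one plus 3,4-bis(benzyloxy)benzaldehyde, whose C8=O7 unit is inserted into the C1–C6 bond (three-membered ring grows to five).
3. Enabling feature: C1 is α to the lactone carbonyl C2 (and to the temporary ester), and C6 is an unsubstituted CH2 that ends on O7. In a cyclopropane fused to lactone ring A (C1–C2–O3–C4–C5) the C1–C6 bond is therefore a homo-Michael acceptor: opening at C6 leaves a C1 enolate that takes up the aldehyde, and the resulting alkoxide closes back onto C6.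
4. Cyclopropane-fused lactone ⇒ intramolecular cyclopropanation of the diazomalonate of an (S)-1-arylallyl alcohol; the carbinol centre C4 comes from a lipase resolution and relays C5, C1 and C8.
5. Ring order: lactone ring A together with the cyclopropane (step 5), then ring B by ring expansion (step 6).

Key step: step 6

Remark: ring atoms are numbered as in 3,7-dioxabicyclo[3.3.0]octan-2-one (C1 fusion carbon next to carbonyl C2, O3, C4 bearing the trihydroxyphenyl group, C5 second fusion carbon, C6H2, O7, C8 bearing the dihydroxyphenyl group) and keep these numbers in all precursors; compounds 1, 4 and 8 are assumed to be purchased.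

**Route**

Step 1
Reactants: 1 3,4,5-tris(benzyloxy)benzaldehyde
Product: 2 rac-1-[3,4,5-tris(benzyloxy)phenyl]prop-2-en-1-ol
Conditions: CH2=CHMgBr (1.2 equiv), THF, −78 to 0 °C; aq NH4Cl
Reagents that add atoms: vinylmagnesium bromide, C=C[Mg]Br
Why: 1,2-addition of a Grignard reagent to an aromatic aldehyde gives the allylic carbinol (future C4–C5–C6) as the racemate, which is resolved in the next step.

Step 2
Reactants: 2 rac-1-[3,4,5-tris(benzyloxy)phenyl]prop-2-en-1-ol
Product: 3 (1S)-1-[3,4,5-tris(benzyloxy)phenyl]prop-2-en-1-ol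
Conditions: Novozym 435 (immobilised Candida antarctica lipase B), vinyl acetate (3 equiv), MTBE, 30 °C, stopped just past half conversion
Reagents that add atoms: none
Why: lipase-catalysed kinetic resolution by enantioselective transesterification should acylate the (R)-alcohol (Kazlauskas rule, aryl as the large and vinyl as the medium group) and leave the (S)-alcohol, which fixes C4.

Step 3
Reactants: 3 (1S)-1-[3,4,5-tris(benzyloxy)phenyl]prop-2-en-1-ol; 4 benzyl hydrogen malonate
Product: 5 benzyl (1S)-1-[3,4,5-tris(benzyloxy)phenyl]prop-2-en-1-yl propanedioate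
Conditions: DCC, DMAP (10 mol %), CH2Cl2, 0 to 23 °C
Reagents that add atoms: none
Why: Steglich esterification of the secondary alcohol with a malonic half ester proceeds under neutral conditions without touching the carbinol centre.

Step 4
Reactants: 5 benzyl (1S)-1-[3,4,5-tris(benzyloxy)phenyl]prop-2-en-1-yl propanedioate
Product: 6 benzyl (1S)-1-[3,4,5-tris(benzyloxy)phenyl]prop-2-en-1-yl 2-diazopropanedioate
Conditions: 4-acetamidobenzenesulfonyl azide, Et3N, MeCN, 0 to 23 °C
Reagents that add atoms: 4-acetamidobenzenesulfonyl azide, CC(=O)Nc1ccc(cc1)S(=O)(=O)N=[N+]=[N-]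
Why: Regitz diazo transfer to the doubly activated malonate methylene is reliable with amine base.

Step 5
Reactants: 6 benzyl (1S)-1-[3,4,5-tris(benzyloxy)phenyl]prop-2-en-1-yl 2-diazopropanedioate
Product: 7 benzyl (1R,4S,5S)-2-oxo-4-[3,4,5-tris(benzyloxy)phenyl]-3-oxabicyclo[3.1.0]hexane-1-carboxylate
Conditions: Rh2(esp)2 (1 mol %; esp = α,α,α′,α′-tetramethyl-1,3-benzenedipropanoate), CH2Cl2, 23 °C, slow addition of 6
Reagents that add atoms: none
Why: intramolecular cyclopropanation of an allyl diazomalonate by a rhodium carbenoid closes lactone ring A and the cyclopropane together; the fusion can only be cis, and C5/C1 should follow C4 by substrate control, the allylic C–H eclipsing the alkene so that the aryl group sits exo, anti to the new CH2.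

Step 6
Reactants: 7 benzyl (1R,4S,5S)-2-oxo-4-[3,4,5-tris(benzyloxy)phenyl]-3-oxabicyclo[3.1.0]hexane-1-carboxylate; 8 3,4-bis(benzyloxy)benzaldehyde
Product: 11 benzyl (3S,3aR,6R,6aS)-6-[3,4-bis(benzyloxy)phenyl]-1-oxo-3-[3,4,5-tris(benzyloxy)phenyl]tetrahydro-1H,3H-furo[3,4-c]furan-6a-carboxylate, via iodomagnesium enolate 9 (not isolated), via iodomagnesium aldolate 10 (not isolated)
Conditions: MgI2 (30 mol %), 8 (1.5 equiv), THF, 65 °C, sealed tube
Reagents that add atoms: none
Why: Proposed new method: MgI2 chelates the lactone–ester 1,3-dicarbonyl unit of 7, iodide opens the doubly activated cyclopropane by SN2 attack at the unsubstituted C6 (homo-Michael addition) to give enolate 9, this adds reversibly to aldehyde 8, and the alkoxide of aldolate 10 displaces iodide from C6 with release of MgI2; the closest known reactions are the MgI2-mediated ring expansions of acceptor-substituted cyclopropanes with imines (to pyrrolidines) and nitrones (to 1,2-oxazinanes) and the Lewis-acid-catalysed (3+2) annulation of donor–acceptor cyclopropanes with aldehydes. The only ring closed is tetrahydrofuran ring B, by 5-exo-tet O-alkylation, so the three-membered ring C1–C5–C6 grows to C1–C5–C6–O7–C8 while lactone ring A stays intact. C4 and C5 are untouched, and the quaternary C1 is set by the ring constraint: only the aldolate that carries C8 on the face of the iodomethyl group can close to the cis-fused bicycle, and retro-aldol returns the other to 9. C8 is selected among the reversibly formed aldolates during ring closure, where the aryl group is expected on the open convex face next to the freely rotating ester rather than folded over lactone ring A; this is the least secure stereochemical call of the route. The step needs iodide attack at C6 and not C5 (C6 is the only primary cyclopropane carbon and the C1–C6 bond is aligned with both carbonyl groups) and O- rather than C-alkylation at the end (the ester makes C1 quaternary in 10, so the aldolate cannot re-form a cyclopropane without first losing the aldehyde).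

Step 7
Reactants: 11 benzyl (3S,3aR,6R,6aS)-6-[3,4-bis(benzyloxy)phenyl]-1-oxo-3-[3,4,5-tris(benzyloxy)phenyl]tetrahydro-1H,3H-furo[3,4-c]furan-6a-carboxylate
Product: 13 (3S,3aR,6S,6aS)-6-(3,4-dihydroxyphenyl)-3-(3,4,5-trihydroxyphenyl)tetrahydro-1H,3H-furo[3,4-c]furan-1-one, via pentahydroxy acid 12 (not isolated)
Conditions: H2 (1 atm), Pd/C (10 wt %), THF–MeOH, 23 °C, stopped at full debenzylation; filter under Ar; then degassed 1,4-dioxane, 95 °C
Reagents that add atoms: none
Why: neutral hydrogenolysis should cleave the five aryl benzyl ethers and the benzyl ester faster than the ring benzylic C–O bonds, and the resulting α-carboxy lactone 12 decarboxylates thermally through the lactone enol, whose protonation can only give the cis-fused bicycle and so sets C1 (position 6a).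

**Compound list**

1 | 3,4,5-tris(benzyloxy)benzaldehyde | O=Cc1cc(OCc2ccccc2)c(OCc2ccccc2)c(OCc2ccccc2)c1 | starting material
2 | rac-1-[3,4,5-tris(benzyloxy)phenyl]prop-2-en-1-ol | C=CC(O)c1cc(OCc2ccccc2)c(OCc2ccccc2)c(OCc2ccccc2)c1 | intermediate
3 | (1S)-1-[3,4,5-tris(benzyloxy)phenyl]prop-2-en-1-ol | C=C[C@H](O)c1cc(OCc2ccccc2)c(OCc2ccccc2)c(OCc2ccccc2)c1 | intermediate
4 | benzyl hydrogen malonate (3-(benzyloxy)-3-oxopropanoic acid) | O=C(O)CC(=O)OCc1ccccc1 | starting material
5 | benzyl (1S)-1-[3,4,5-tris(benzyloxy)phenyl]prop-2-en-1-yl propanedioate | C=C[C@H](OC(=O)CC(=O)OCc1ccccc1)c1cc(OCc2ccccc2)c(OCc2ccccc2)c(OCc2ccccc2)c1 | intermediate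
6 | benzyl (1S)-1-[3,4,5-tris(benzyloxy)phenyl]prop-2-en-1-yl 2-diazopropanedioate | C=C[C@H](OC(=O)C(=[N+]=[N-])C(=O)OCc1ccccc1)c1cc(OCc2ccccc2)c(OCc2ccccc2)c(OCc2ccccc2)c1 | intermediate
7 | benzyl (1R,4S,5S)-2-oxo-4-[3,4,5-tris(benzyloxy)phenyl]-3-oxabicyclo[3.1.0]hexane-1-carboxylate (aryl exo, anti to the cyclopropane CH2) | O=C1O[C@H](c3cc(OCc4ccccc4)c(OCc4ccccc4)c(OCc4ccccc4)c3)[C@H]2C[C@@]12C(=O)OCc1ccccc1 | intermediate
8 | 3,4-bis(benzyloxy)benzaldehyde | O=Cc1ccc(OCc2ccccc2)c(OCc2ccccc2)c1 | starting material
9 | iodomagnesium enolate: benzyl (4S,5S)-4-(iodomethyl)-2-[(iodomagnesio)oxy]-5-[3,4,5-tris(benzyloxy)phenyl]-4,5-dihydrofuran-3-carboxylate | IC[C@H]1C(C(=O)OCc2ccccc2)=C(O[Mg]I)O[C@@H]1c1cc(OCc2ccccc2)c(OCc2ccccc2)c(OCc2ccccc2)c1 | intermediate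
10 | iodomagnesium aldolate: benzyl (3S,4S,5S)-3-{(R)-[3,4-bis(benzyloxy)phenyl][(iodomagnesio)oxy]methyl}-4-(iodomethyl)-2-oxo-5-[3,4,5-tris(benzyloxy)phenyl]oxolane-3-carboxylate (carbinol carbon cis to the iodomethyl group) | O=C1O[C@H](c3cc(OCc4ccccc4)c(OCc4ccccc4)c(OCc4ccccc4)c3)[C@@H](CI)[C@@]1(C(=O)OCc1ccccc1)[C@H](O[Mg]I)c1ccc(OCc2ccccc2)c(OCc2ccccc2)c1 | intermediate
11 | benzyl (3S,3aR,6R,6aS)-6-[3,4-bis(benzyloxy)phenyl]-1-oxo-3-[3,4,5-tris(benzyloxy)phenyl]tetrahydro-1H,3H-furo[3,4-c]furan-6a-carboxylate (cis-fused, both aryl groups exo) | O=C1O[C@H](c3cc(OCc4ccccc4)c(OCc4ccccc4)c(OCc4ccccc4)c3)[C@H]2CO[C@H](c3ccc(OCc4ccccc4)c(OCc4ccccc4)c3)[C@@]12C(=O)OCc1ccccc1 | intermediate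
12 | (3S,3aR,6R,6aS)-6-(3,4-dihydroxyphenyl)-1-oxo-3-(3,4,5-trihydroxyphenyl)tetrahydro-1H,3H-furo[3,4-c]furan-6a-carboxylic acid | O=C1O[C@H](c3cc(O)c(O)c(O)c3)[C@H]2CO[C@H](c3ccc(O)c(O)c3)[C@@]12C(=O)O | intermediate
13 | (3S,3aR,6S,6aS)-6-(3,4-dihydroxyphenyl)-3-(3,4,5-trihydroxyphenyl)tetrahydro-1H,3H-furo[3,4-c]furan-1-one | O=C1O[C@H](c2cc(O)c(O)c(O)c2)[C@H]2CO[C@H](c3ccc(O)c(O)c3)[C@@H]12 | target

**Step count and risks**

Total steps: 7. Longest linear sequence: 7 (1 → 2 → 3 → 5 → 6 → 7 → 11 → 13).

Steps most likely to fail: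

1. Step 6 (proposed new method). Two processes may go wrong. The stabilised enolate may re-close to the cyclopropane faster than it is captured by the electron-rich aldehyde. The exo/endo selection at C8 may be low or reversed, because the aryl group has to settle cis to the C1 ester. Fallback with known chemistry, setting out from 7 and 8 and returning at 11: aldehyde 8 is condensed with N-methylhydroxylamine to the (Z)-nitrone F1. The known MgI2-promoted homo-(3+2) annulation of nitrones with cyclopropane-1,1-dicarbonyl compounds joins F1 and 7 to the cis-fused tetrahydro-1,2-oxazine F2 (ring oxygen on C6, C8 on C1). Zn/AcOH cleaves the N–O bond to amino alcohol F3. Exhaustive methylation (MeI, K2CO3) gives ammonium salt F4. On warming, F4 ionises at the electron-rich benzylic carbon C8 (C1 carries no hydrogen, so Hofmann elimination is excluded) and the C6 hydroxyl closes ring B to 11. This closure by oxygen onto a planar benzylic cation is stereoconvergent at C8.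

2. Step 5. The carbenoid may add to the wrong alkene face (aryl endo at C4 relative to the cyclopropane), or be diverted into aromatic substitution on the electron-rich aryl ring. Fallback, setting out from 5 (bypassing 6) and returning at 7 with no new isolated compound (F0): oxidative radical cyclisation of the allylic malonate with Mn(OAc)3·2H2O and Cu(OAc)2 in AcOH at 60 °C, a known route from allylic malonates and β-keto esters to 3-oxabicyclo[3.1.0]hexan-2-ones. The malonyl radical closes 5-exo-trig through a chair-like transition state with the aryl group pseudo-equatorial (C4/C5 trans), and copper-mediated oxidation closes the primary radical onto the still acidic C1.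

3. Step 7. Once the para-hydroxyl groups are free, hydrogenolysis may go on to cleave the benzylic lactone bond C4–O3 or the benzylic ether bond C8–O7; the free polyphenol may also oxidise during the thermal stage. Fallback, setting out from 11 and returning at 12 with no new compound (F0): Lewis-acid debenzylation with BCl3 and pentamethylbenzene as cation scavenger (CH2Cl2, −78 °C) removes all six benzyl groups without a reducing metal; 12 is then decarboxylated as in step 7 to give 13.

**Further compounds**

F1 | step 6 | (Z)-N-methyl-1-[3,4-bis(benzyloxy)phenyl]methanimine N-oxide (nitrone of 8) | C/[N+]([O-])=C/c1ccc(OCc2ccccc2)c(OCc2ccccc2)c1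
F2 | step 6 | cis-fused N-methyl tetrahydro-1,2-oxazine–lactone benzyl ester (ring O on C6, aryl-bearing C8 on C1, C4 aryl exo; one C8 epimer drawn) | O=C1O[C@H](c3cc(OCc4ccccc4)c(OCc4ccccc4)c(OCc4ccccc4)c3)[C@H]2CON(C)[C@H](c3ccc(OCc4ccccc4)c(OCc4ccccc4)c3)[C@@]12C(=O)OCc1ccccc1
F3 | step 6 | benzyl (3S,4R,5S)-3-{[3,4-bis(benzyloxy)phenyl](methylamino)methyl}-4-(hydroxymethyl)-2-oxo-5-[3,4,5-tris(benzyloxy)phenyl]oxolane-3-carboxylate (one C8 epimer drawn) | O=C1O[C@H](c3cc(OCc4ccccc4)c(OCc4ccccc4)c(OCc4ccccc4)c3)[C@@H](CO)[C@@]1(C(=O)OCc1ccccc1)[C@H](NC)c1ccc(OCc2ccccc2)c(OCc2ccccc2)c1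
F4 | step 6 | trimethylammonium iodide derived from F3 | O=C1O[C@H](c3cc(OCc4ccccc4)c(OCc4ccccc4)c(OCc4ccccc4)c3)[C@@H](CO)[C@@]1(C(=O)OCc1ccccc1)[C@H]([N+](C)(C)C)c1ccc(OCc2ccccc2)c(OCc2ccccc2)c1.[I-]
F0 | step 5 | none | none
F0 | step 7 | none | none
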